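The route rests on cutting the O1–C8a bond of ring C, so the ring oxygen is supplied last by the side chain and not by ring A. Ring A then needs only its C5, C6 and C7 oxygens and comes from symmetric 2-methoxyresorcinol. The feature exploited is that ring A has a single C–H bond next to the carbon bearing the C4 carbonyl. This is C8a–H, which lies para to the C6 methoxyl, while C5 on the other side is already oxygenated. In one operation a palladium-catalysed dehydrogenative coupling joins the C2 enol oxygen to C8a and closes the pyranone. The precursor is an open 1,3-diaryl-1,3-diketone with a bis-MOM-protected ring A and a 4-benzyloxyphenyl ring B.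

Key step: step 4

Remark: flavone numbering (O1, C2 to C8a, primed ring B) is also used for the open-chain compounds, so C8a is C6 of the aryl ketone; methyl 4-(benzyloxy)benzoate is assumed to be purchased, which saves a benzylation; the 4'-oxygen stays a benzyl ether through step 4 because a prenyl alkene would react with palladium and the perester.

Step 1
Reactants: 1 2-methoxyresorcinol
Product: 2 1-(2,4-dihydroxy-3-methoxyphenyl)ethanone
Conditions: AcOH (1.2 equiv), BF3·OEt2 (solvent), 85 °C; then aq NaOAc
Reagents that add atoms: acetic acid, CC(=O)O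
Why: Friedel–Crafts (Nencki-type) C-acylation of an activated resorcinol, in which the two positions ortho/para to the hydroxyls are equivalent by symmetry, the third free carbon is meta to both, and the hydrogen-bonded ketone deactivates the ring against a second acylation.

Step 2
Reactants: 2 1-(2,4-dihydroxy-3-methoxyphenyl)ethanone
Product: 3 1-[3-methoxy-2,4-bis(methoxymethoxy)phenyl]ethanone
Conditions: NaH (2.4 equiv), MOMCl (2.6 equiv), DMF, 0 °C to rt
Reagents that add atoms: chloromethyl methyl ether, COCCl
Why: Williamson-type O-alkylation, in which complete deprotonation with NaH breaks the hydrogen bond between the ortho hydroxyl and the ketone, so both phenoxides should be acetalised by the very reactive MOMCl before the ketone is enolised.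

Step 3
Reactants: 3 1-[3-methoxy-2,4-bis(methoxymethoxy)phenyl]ethanone; 4 methyl 4-(benzyloxy)benzoate
Product: 6 1-[3-methoxy-2,4-bis(methoxymethoxy)phenyl]-3-[4-(benzyloxy)phenyl]propane-1,3-dione, via sodium diketonate 5 (not isolated)
Conditions: NaH (3 equiv), THF, 65 °C; then AcOH, 0 °C
Reagents that add atoms: sodium hydride, [Na+].[H-] (supplies only the sodium of 5)
Why: Crossed Claisen condensation in which only 3 can form an enolate and only 4 can act as acyl donor, driven forward by irreversible deprotonation of the 1,3-diketone, with acetals and benzyl ether inert to base.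

Step 4
Reactants: 6 1-[3-methoxy-2,4-bis(methoxymethoxy)phenyl]-3-[4-(benzyloxy)phenyl]propane-1,3-dione
Product: 7 4'-benzyloxy-6-methoxy-5,7-bis(methoxymethoxy)flavone
Conditions: Pd(OAc)2 (10 mol %), 3-nitropyridine (10 mol %), t-BuOOBz (2 equiv), C6F6/DMI, 90 °C, N2
Reagents that add atoms: none
Why: Proposed new method: ligand exchange puts the diketone on Pd(OAc)2 as its enolate, 3-nitropyridine and carboxylate open the resting O,O'-chelate to a monodentate enolate, and after rotation about C3–C4 the C8a–H bond is cleaved by carboxylate-assisted concerted metalation–deprotonation to give a seven-membered oxapalladacycle. The perester oxidises this divalent palladacycle to tetravalent palladium, from which C(aryl)–O reductive elimination forms O1–C8a and returns divalent palladium; a perester is preferred because trivalent-iodine and N–F oxidants would first attack the nucleophilic C3 of the diketone. The closest known reaction types are the dehydrogenative lactonisation of biaryl-2-carboxylic acids to benzocoumarins and the perester-driven cyclisation of 2-arylphenols to dibenzofurans, the enol being a vinylogous carboxylic acid with the same oxygen-to-C–H distance. Ring C closes as a six-membered ring by contraction of the seven-membered metallacycle, and no stereocentre is created. Within ring A the site is fixed by the substrate, since C5 carries oxygen and C8–H cannot lead to a six-membered ring. Between the rings the choice has to be electronic, because the tautomeric oxygen on C4 can reach C2'–H and C6'–H of ring B through a palladacycle of equal size: C8a is para to the C6 methoxyl on a trioxygenated ring, the ring B sites are meta to their only donor, and the electron-poor pyridine keeps the metal electrophilic enough to respond to this difference.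

Step 5
Reactants: 7 4'-benzyloxy-6-methoxy-5,7-bis(methoxymethoxy)flavone
Product: 8 4'-hydroxy-6-methoxy-5,7-bis(methoxymethoxy)flavone
Conditions: H2 (1 atm), 10% Pd/C, EtOAc/THF, rt
Reagents that add atoms: none
Why: Heterogeneous hydrogenolysis of a benzyl aryl ether, under which at one atmosphere and neutral pH the vinylogous-ester C2=C3 bond and the MOM acetals should stay untouched.

Step 6
Reactants: 8 4'-hydroxy-6-methoxy-5,7-bis(methoxymethoxy)flavone; 9 prenyl bromide
Product: 10 6-methoxy-5,7-bis(methoxymethoxy)-4'-(prenyloxy)flavone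
Conditions: K2CO3 (1.5 equiv), acetone, 50 °C
Reagents that add atoms: none
Why: Williamson ether synthesis by SN2 attack of the only free phenoxide on the primary allylic bromide.

Step 7
Reactants: 10 6-methoxy-5,7-bis(methoxymethoxy)-4'-(prenyloxy)flavone
Product: 13 3-hydroxy-6-methoxy-5,7-bis(methoxymethoxy)-4'-(prenyloxy)flavone, via 3-lithioflavone 11 (not isolated), via dimethyl 3-flavonylboronate 12 (not isolated)
Conditions: LiN(i-Pr)2 (1.5 equiv), THF, −78 °C; B(OMe)3 (3 equiv), −78 to 0 °C; AcOH, 30% H2O2, 0 °C to rt
Reagents that add atoms: hydrogen peroxide, OO (the C3 oxygen); lithium diisopropylamide, [Li]N(C(C)C)C(C)C (only the lithium of 11); trimethyl borate, COB(OC)OC (only the B(OMe)2 group of 12)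
Why: Deprotonation of a flavone at C3 by lithium diisopropylamide (vinylic C–H next to the lithium-binding C4 carbonyl), borate trapping and peroxide-induced 1,2-migration from boron to oxygen is an established flavone-to-flavonol sequence, and neither the amide base at −78 °C nor weakly acidic H2O2 should touch the trisubstituted alkene.

Step 8
Reactants: 13 3-hydroxy-6-methoxy-5,7-bis(methoxymethoxy)-4'-(prenyloxy)flavone
Product: 14 3,5,7-trihydroxy-6-methoxy-4'-(prenyloxy)flavone
Conditions: HCl (0.5 M in MeOH), THF, rt
Reagents that add atoms: none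
Why: Acid-catalysed acetal methanolysis, in which the MOM groups ionise through an oxocarbenium ion far more readily than the aryl prenyl ether ionises to an allyl cation, so dilute acid at room temperature should free O5 and O7 and leave the 4'-ether in place.

Compound list
1 | 2-methoxyresorcinol (2-methoxybenzene-1,3-diol) | COc1c(O)cccc1O | starting material
2 | 1-(2,4-dihydroxy-3-methoxyphenyl)ethanone | CC(=O)c1ccc(O)c(OC)c1O | intermediate
3 | 1-[3-methoxy-2,4-bis(methoxymethoxy)phenyl]ethanone | CC(=O)c1ccc(OCOC)c(OC)c1OCOC | intermediate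
4 | methyl 4-(benzyloxy)benzoate | COC(=O)c1ccc(OCc2ccccc2)cc1 | starting material
5 | sodium (Z)-enolate of diketone 6 | [Na+].[O-]/C(=C\C(=O)c1ccc(OCOC)c(OC)c1OCOC)c1ccc(OCc2ccccc2)cc1 | intermediate (not isolated)
6 | 1-[3-methoxy-2,4-bis(methoxymethoxy)phenyl]-3-[4-(benzyloxy)phenyl]propane-1,3-dione | COCOc1ccc(C(=O)CC(=O)c2ccc(OCc3ccccc3)cc2)c(OCOC)c1OC | intermediate
7 | 4'-benzyloxy-6-methoxy-5,7-bis(methoxymethoxy)flavone | COCOc1cc2oc(-c3ccc(OCc4ccccc4)cc3)cc(=O)c2c(OCOC)c1OC | intermediate
8 | 4'-hydroxy-6-methoxy-5,7-bis(methoxymethoxy)flavone | COCOc1cc2oc(-c3ccc(O)cc3)cc(=O)c2c(OCOC)c1OC | intermediate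
9 | prenyl bromide (1-bromo-3-methylbut-2-ene) | CC(C)=CCBr | starting material
10 | 6-methoxy-5,7-bis(methoxymethoxy)-4'-(prenyloxy)flavone | COCOc1cc2oc(-c3ccc(OCC=C(C)C)cc3)cc(=O)c2c(OCOC)c1OC | intermediate
11 | 3-lithio derivative of 10 | [Li]c1c(-c2ccc(OCC=C(C)C)cc2)oc2cc(OCOC)c(OC)c(OCOC)c2c1=O | intermediate (not isolated)
12 | dimethyl boronate at C3 of 10 | COB(OC)c1c(-c2ccc(OCC=C(C)C)cc2)oc2cc(OCOC)c(OC)c(OCOC)c2c1=O | intermediate (not isolated)
13 | 3-hydroxy-6-methoxy-5,7-bis(methoxymethoxy)-4'-(prenyloxy)flavone | COCOc1cc2oc(-c3ccc(OCC=C(C)C)cc3)c(O)c(=O)c2c(OCOC)c1OC | intermediate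
14 | 3,5,7-trihydroxy-6-methoxy-4'-(prenyloxy)flavone | COc1c(O)cc2oc(-c3ccc(OCC=C(C)C)cc3)c(O)c(=O)c2c1O | target

Total step count: 8. Longest linear sequence: 8 steps (1 to 14).

Steps most likely to fail

**Step 4 (proposed new method).**
- Palladium may rest as the inert O,O'-bis(diketonate).
- The perester may oxygenate the nucleophilic C3 instead of the palladacycle.
- Palladation may take place on ring B.
- Acid released during turnover may strip the C5 acetal, after which dehydrative closure through O5 would take over.

The fallback uses known chemistry, places the ring oxygen on ring A first, sets out from 1 and returns at 7. Compound 1 is acetalised with MOMCl and i-Pr2NEt to 2-methoxy-1,3-bis(methoxymethoxy)benzene F1. Sterically controlled C–H borylation ([Ir(OMe)(cod)]2, 4,4'-di-tert-butyl-2,2'-bipyridine, B2pin2, THF, 80 °C) should go to the only carbon without an ortho neighbour, para to the methoxyl. This gives 2-[4-methoxy-3,5-bis(methoxymethoxy)phenyl]-4,4,5,5-tetramethyl-1,3,2-dioxaborolane F2. NaBO3·4H2O in THF/water oxidises it to 4-methoxy-3,5-bis(methoxymethoxy)phenol F3. One equivalent of N-iodosuccinimide iodinates one of the two equivalent ortho positions to give 2-iodo-4-methoxy-3,5-bis(methoxymethoxy)phenol F4. Carbonylative Sonogashira coupling with purchased 1-(benzyloxy)-4-ethynylbenzene under CO (PdCl2(PPh3)2, Et2NH, 60 to 100 °C), followed by amine-mediated six-membered closure of the ynone, gives 7.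

**Step 7.**
- Deprotonation may compete at C8 (between O1 and the C7 acetal) or at the allylic OCH2.
- The lithiated pyranone may open by β-elimination on warming.

The fallback replaces deprotonation by electrophilic oxidation before the alkene is present; it sets out from 7 and returns at 14. Compound 7 is epoxidised at C2=C3 with dimethyldioxirane (acetone/CH2Cl2, 0 °C) to the racemic cis-fused 2,3-epoxyflavanone F5. A trace of p-TsOH isomerises this to 4'-benzyloxy-3-hydroxy-6-methoxy-5,7-bis(methoxymethoxy)flavone F6. MOMCl and i-Pr2NEt give 4'-benzyloxy-6-methoxy-3,5,7-tris(methoxymethoxy)flavone F7. Hydrogenolysis (H2, Pd/C) gives 4'-hydroxy-6-methoxy-3,5,7-tris(methoxymethoxy)flavone F8. Prenyl bromide 9 with K2CO3 gives 6-methoxy-3,5,7-tris(methoxymethoxy)-4'-(prenyloxy)flavone F9. Methanolic HCl as in step 8 gives 14.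

**Step 8.**
- The prenyl ether may ionise in acid, with loss of the prenyl group or its migration to carbon, before the slower C7 acetal is cleaved.

The fallback moves the acid step ahead of the prenylation and ends with a base-labile protecting set; it sets out from 7 and returns at 14. Compound 7 is hydroxylated at C3 to F6 as in the preceding fallback. With no prenyl group present, methanolic HCl at reflux gives 4'-benzyloxy-3,5,7-trihydroxy-6-methoxyflavone F10. Ac2O, pyridine and DMAP give 4'-benzyloxy-6-methoxyflavone-3,5,7-triyl triacetate F11. Hydrogenolysis (H2, Pd/C, EtOAc) gives 4'-hydroxy-6-methoxyflavone-3,5,7-triyl triacetate F12. Mitsunobu etherification with 3-methylbut-2-en-1-ol (PPh3, DIAD, THF, 0 °C) gives 6-methoxy-4'-(prenyloxy)flavone-3,5,7-triyl triacetate F13. Catalytic K2CO3 in MeOH at 0 °C under argon removes the acetates to give 14, so the prenyl ether never meets acid.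

Further compounds
F1 | step 4 | 2-methoxy-1,3-bis(methoxymethoxy)benzene | COCOc1cccc(OCOC)c1OC
F2 | step 4 | 2-[4-methoxy-3,5-bis(methoxymethoxy)phenyl]-4,4,5,5-tetramethyl-1,3,2-dioxaborolane | COCOc1cc(B2OC(C)(C)C(C)(C)O2)cc(OCOC)c1OC
F3 | step 4 | 4-methoxy-3,5-bis(methoxymethoxy)phenol | COCOc1cc(O)cc(OCOC)c1OC
F4 | step 4 | 2-iodo-4-methoxy-3,5-bis(methoxymethoxy)phenol | COCOc1cc(O)c(I)c(OCOC)c1OC
F5 | step 7 | racemic cis-fused 2,3-epoxyflavanone from 7 (one enantiomer drawn) | O=C1c2c(OCOC)c(OC)c(OCOC)cc2O[C@]2(c3ccc(OCc4ccccc4)cc3)O[C@H]12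
F6 | step 7 | 4'-benzyloxy-3-hydroxy-6-methoxy-5,7-bis(methoxymethoxy)flavone | COCOc1cc2oc(-c3ccc(OCc4ccccc4)cc3)c(O)c(=O)c2c(OCOC)c1OC
F7 | step 7 | 4'-benzyloxy-6-methoxy-3,5,7-tris(methoxymethoxy)flavone | COCOc1cc2oc(-c3ccc(OCc4ccccc4)cc3)c(OCOC)c(=O)c2c(OCOC)c1OC
F8 | step 7 | 4'-hydroxy-6-methoxy-3,5,7-tris(methoxymethoxy)flavone | COCOc1cc2oc(-c3ccc(O)cc3)c(OCOC)c(=O)c2c(OCOC)c1OC
F9 | step 7 | 6-methoxy-3,5,7-tris(methoxymethoxy)-4'-(prenyloxy)flavone | COCOc1cc2oc(-c3ccc(OCC=C(C)C)cc3)c(OCOC)c(=O)c2c(OCOC)c1OC
F10 | step 8 | 4'-benzyloxy-3,5,7-trihydroxy-6-methoxyflavone | COc1c(O)cc2oc(-c3ccc(OCc4ccccc4)cc3)c(O)c(=O)c2c1O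
F11 | step 8 | 4'-benzyloxy-6-methoxyflavone-3,5,7-triyl triacetate | COc1c(OC(C)=O)cc2oc(-c3ccc(OCc4ccccc4)cc3)c(OC(C)=O)c(=O)c2c1OC(C)=O
F12 | step 8 | 4'-hydroxy-6-methoxyflavone-3,5,7-triyl triacetate | COc1c(OC(C)=O)cc2oc(-c3ccc(O)cc3)c(OC(C)=O)c(=O)c2c1OC(C)=O
F13 | step 8 | 6-methoxy-4'-(prenyloxy)flavone-3,5,7-triyl triacetate | COc1c(OC(C)=O)cc2oc(-c3ccc(OCC=C(C)C)cc3)c(OC(C)=O)c(=O)c2c1OC(C)=O
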